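**Strategy**

The route rests on reading C4, the vinylic CH of ring B between C4a of ring A and C3 (which carries the formyl carbon C9), as a carbonyl carbon. Transposing the C4=C3–C9=O enal gives a C4 ketone flanked by a C3=C9 enol ether, so C4 can be supplied by carbon monoxide. One palladium-catalysed carbonylative Heck reaction then forges C4a–C4 and C4–C3 and closes ring B. Its precursor is an open-chain methyl enol ether that already carries both stereocentres (C1 with rings A and C, C2 with a silylated hydroxymethyl group) and a bromine at C4a, built by two auxiliary-controlled steps from one oxazolidinone.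

Key step: step 14

Remark (numbering): ring A is the fused benzene ring (C4a, C5–C8, C8a), ring B the dihydro ring (C1 bears ring C, C2 bears CH2OH, C3 bears the formyl carbon C9, C4 is the vinylic CH), ring C the pendant aryl group; the target is 1S,2R (trans).

Remark (auxiliary): by the usual chelate models the R enantiomer of 4-benzyl-2-oxazolidinone is the one that leads to 1S,2R; the S auxiliary would give the mirror image, so the R series is used throughout.

Remark (protecting groups): the phenols are carried as triisopropylsilyl (TIPS) ethers, which tolerate base better than tert-butyldimethylsilyl ethers, and the primary alcohol as a tert-butyldimethylsilyl (TBS) ether; ArA = 6-bromo-2-methoxy-3-[(triisopropylsilyl)oxy]phenyl, ArC = 3-methoxy-4-[(triisopropylsilyl)oxy]phenyl.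

Assumption: step 13 is written for the E enol ether; any Z isomer formed with it has the same connectivity, is not separated, and converges because the C3=C9 geometry is erased in step 15.

**Route**

Step 1
Reactants: 1 2,3-dihydroxybenzaldehyde
Product: 3 3-(benzyloxy)-2-methoxybenzaldehyde, via sodium 2-(benzyloxy)-6-formylphenolate 2 (not isolated)
Conditions: NaH (2.1 equiv), DMSO, 20 °C; BnBr (1.0 equiv); then MeI (1.5 equiv), 20 °C
Reagents that add atoms: benzyl bromide, BrCc1ccccc1; iodomethane, CI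
Why: Regioselective O-alkylation of the catechol dianion followed by Williamson methylation in the same flask, in which the 3-phenoxide (neither conjugated to nor chelated by the formyl group) is the more nucleophilic site and takes the benzyl group, leaving the 2-phenoxide for iodomethane.

Step 2
Reactants: 3 3-(benzyloxy)-2-methoxybenzaldehyde
Product: 4 3-hydroxy-2-methoxybenzaldehyde
Conditions: H2 (1 atm), Pd/C, EtOAc, 20 °C
Reagents that add atoms: none
Why: Hydrogenolysis of an aryl benzyl ether over Pd/C at atmospheric pressure in ethyl acetate is much faster than reduction of the aryl aldehyde, and no halogen is present yet.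

Step 3
Reactants: 4 3-hydroxy-2-methoxybenzaldehyde
Product: 5 6-bromo-3-hydroxy-2-methoxybenzaldehyde
Conditions: NBS, MeCN, 0 °C
Reagents that add atoms: N-bromosuccinimide, O=C1CCC(=O)N1Br
Why: Electrophilic aromatic bromination steered by the free phenol to its para position (the future C4a), since one ortho position is occupied by the methoxy group and the other lies para to the formyl group, in line with the para bromination of 3-hydroxybenzaldehyde.

Step 4
Reactants: 5 6-bromo-3-hydroxy-2-methoxybenzaldehyde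
Product: 6 6-bromo-2-methoxy-3-[(triisopropylsilyl)oxy]benzaldehyde
Conditions: TIPSCl, imidazole, DMF, 20 °C
Reagents that add atoms: chlorotriisopropylsilane, CC(C)[Si](Cl)(C(C)C)C(C)C
Why: Imidazole-promoted silylation of a phenol gives the silyl ether that masks the C7 oxygen until the last step.

Step 5
Reactants: 7 (R)-4-benzyl-2-oxazolidinone; 8 diethylphosphonoacetic acid
Product: 10 diethyl {2-[(4R)-4-benzyl-2-oxo-1,3-oxazolidin-3-yl]-2-oxoethyl}phosphonate, via (diethoxyphosphoryl)acetic pivalic anhydride 9 (not isolated)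
Conditions: PivCl, Et3N, THF, −20 °C; then 7, LiCl, 20 °C
Reagents that add atoms: none
Why: N-Acylation of the oxazolidinone through a mixed pivalic anhydride, which the LiCl-activated auxiliary attacks at the less hindered phosphonoacetyl carbonyl.

Step 6
Reactants: 6 6-bromo-2-methoxy-3-[(triisopropylsilyl)oxy]benzaldehyde; 10 diethyl {2-[(4R)-4-benzyl-2-oxo-1,3-oxazolidin-3-yl]-2-oxoethyl}phosphonate
Product: 11 (4R)-4-benzyl-3-[(2E)-3-ArA-prop-2-enoyl]-1,3-oxazolidin-2-one
Conditions: LiCl, i-Pr2NEt, MeCN, 20 °C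
Reagents that add atoms: none
Why: Horner–Wadsworth–Emmons olefination under Masamune–Roush conditions gives the E enoyl imide and is mild enough for the aryl silyl ether and the non-enolisable, ortho-disubstituted aldehyde.

Step 7
Reactants: 12 4-bromo-2-methoxyphenol
Product: 13 (4-bromo-2-methoxyphenoxy)triisopropylsilane
Conditions: TIPSCl, imidazole, DMF, 20 °C
Reagents that add atoms: chlorotriisopropylsilane, CC(C)[Si](Cl)(C(C)C)C(C)C
Why: Silylation of the phenol removes the acidic proton so that the aryl bromide can be turned into a Grignard reagent.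

Step 8
Reactants: 11 (4R)-4-benzyl-3-[(2E)-3-ArA-prop-2-enoyl]-1,3-oxazolidin-2-one; 13 (4-bromo-2-methoxyphenoxy)triisopropylsilane
Product: 15 (4R)-4-benzyl-3-[(3S)-3-ArA-3-ArC-propanoyl]-1,3-oxazolidin-2-one, via {3-methoxy-4-[(triisopropylsilyl)oxy]phenyl}magnesium bromide 14 (not isolated)
Conditions: 13, Mg, THF, 45 °C; CuBr·SMe2 (1.5 equiv), THF/Me2S, −40 °C; then 11, −40 to −10 °C; aq NH4Cl
Reagents that add atoms: none
Why: Copper-mediated conjugate addition of an aryl Grignard reagent to an N-enoyl oxazolidinone, in which the benzyl group of the R auxiliary covers one face of the magnesium-chelated syn-s-cis enoyl unit so that the ring C aryl group arrives from the other face and sets C1 as S, while the aryl bromide is inert to the arylcopper species at this temperature.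

Step 9
Reactants: 15 (4R)-4-benzyl-3-[(3S)-3-ArA-3-ArC-propanoyl]-1,3-oxazolidin-2-one
Product: 17 (4R)-4-benzyl-3-[(2S,3S)-3-ArA-3-ArC-2-(hydroxymethyl)propanoyl]-1,3-oxazolidin-2-one, via its trichlorotitanium Z-enolate 16 (not isolated)
Conditions: TiCl4, i-Pr2NEt, CH2Cl2, 0 °C; then 1,3,5-trioxane, TiCl4, 0 °C
Reagents that add atoms: 1,3,5-trioxane, C1OCOCO1
Why: Evans hydroxymethylation of a chelated chlorotitanium Z-enolate with Lewis-acid-activated trioxane, in which the electrophile attacks the face opposite the benzyl group, which is also the face away from the bulky ring A substituent of C1 in its allylic-strain-minimised conformer (matched case), so that C2 is set with the relative configuration of the trans ring.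

Step 10
Reactants: 17 (4R)-4-benzyl-3-[(2S,3S)-3-ArA-3-ArC-2-(hydroxymethyl)propanoyl]-1,3-oxazolidin-2-one
Product: 18 (4R)-4-benzyl-3-[(2S,3S)-3-ArA-3-ArC-2-({[tert-butyl(dimethyl)silyl]oxy}methyl)propanoyl]-1,3-oxazolidin-2-one
Conditions: TBSCl, imidazole, DMF, 20 °C
Reagents that add atoms: tert-butylchlorodimethylsilane, CC(C)(C)[Si](C)(C)Cl
Why: Silylation of the primary alcohol distinguishes this hydroxymethyl arm from the one that the next step creates, which is what keeps C2 a stereocentre.

Step 11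
Reactants: 18 (4R)-4-benzyl-3-[(2S,3S)-3-ArA-3-ArC-2-({[tert-butyl(dimethyl)silyl]oxy}methyl)propanoyl]-1,3-oxazolidin-2-one
Product: 19 (2R,3S)-3-ArA-3-ArC-2-({[tert-butyl(dimethyl)silyl]oxy}methyl)propan-1-ol
Conditions: LiBH4, MeOH (1 equiv), Et2O, 0 °C
Reagents that add atoms: none
Why: Reductive removal of the auxiliary, in which methanol-activated LiBH4 reduces the exocyclic imide carbonyl to the primary alcohol and releases the oxazolidinone, leaves the aryl bromide and silyl ethers untouched, and at low temperature gives the borate-bound alkoxide no chance to relay the silyl group to the new hydroxyl.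

Step 12
Reactants: 19 (2R,3S)-3-ArA-3-ArC-2-({[tert-butyl(dimethyl)silyl]oxy}methyl)propan-1-ol
Product: 20 (2S,3S)-3-ArA-3-ArC-2-({[tert-butyl(dimethyl)silyl]oxy}methyl)propanal
Conditions: Dess–Martin periodinane, NaHCO3, CH2Cl2, 0 to 20 °C
Reagents that add atoms: none
Why: Dess–Martin oxidation under buffered, non-basic conditions gives the aldehyde without epimerising the α-centre C2 or eliminating the β-silyloxy group.

Step 13
Reactants: 20 (2S,3S)-3-ArA-3-ArC-2-({[tert-butyl(dimethyl)silyl]oxy}methyl)propanal; 21 (methoxymethyl)triphenylphosphonium chloride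
Product: 23 (1E,3R,4S)-4-ArA-4-ArC-3-({[tert-butyl(dimethyl)silyl]oxy}methyl)-1-methoxybut-1-ene, via (methoxymethylidene)triphenylphosphorane 22 (not isolated)
Conditions: 21, NaN(SiMe3)2, THF, 0 °C; then 20, −78 to 0 °C
Reagents that add atoms: none
Why: Wittig methoxymethylenation, in which the ylide adds to the aldehyde faster than it enolises it, so that C2 keeps its configuration while the aldehyde carbon becomes C3 and the ylide carbon becomes C9.

Step 14
Reactants: 23 (1E,3R,4S)-4-ArA-4-ArC-3-({[tert-butyl(dimethyl)silyl]oxy}methyl)-1-methoxybut-1-ene; 24 carbon monoxide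
Product: 25 (2E,3R,4S)-3-({[tert-butyl(dimethyl)silyl]oxy}methyl)-5-methoxy-2-(methoxymethylidene)-4-{3-methoxy-4-[(triisopropylsilyl)oxy]phenyl}-6-[(triisopropylsilyl)oxy]-3,4-dihydronaphthalen-1(2H)-one
Conditions: CO (20 bar), Pd(OAc)2 (10 mol %), Xantphos (12 mol %), Et3N (3 equiv), toluene, 90 °C
Reagents that add atoms: none
Why: Zerovalent palladium formed from Pd(OAc)2 and Xantphos inserts into the C4a–Br bond, CO insertion gives an aroylpalladium bromide, this adds syn across the C3=C9 enol ether with the acyl carbon bonding to the nucleophilic C3, and β-hydride elimination of the C3 hydrogen after rotation about C3–C9, followed by loss of HBr to Et3N, returns the catalyst and leaves the methoxymethylidene ketone. The closest known reactions are the intramolecular acylpalladation (carbonylative Heck) closure of ortho-alkenyl aryl halides to indanones and tetralones and the intermolecular carbonylative Heck reaction of aryl bromides with vinyl ethers to 3-alkoxy enones. Ring B closes in a 6-exo-trig mode, forming C4a–C4 and C4–C3. No stereocentre is created; C1 and C2 are spectators, and because C3 carries the only β-hydrogen of the alkylpalladium intermediate the double bond can only re-form between C3 and C9. The step needs CO uptake to outrun direct 5-exo Heck closure to an indane, which the wide-bite-angle ligand and the CO pressure secure, and it needs closure onto ring A only, which the position of the bromine fixes. Excess Et3N and a moderate temperature remove the palladium hydride quickly so that it does not carry the exocyclic double bond into ring B.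

Step 15
Reactants: 25 (2E,3R,4S)-3-({[tert-butyl(dimethyl)silyl]oxy}methyl)-5-methoxy-2-(methoxymethylidene)-4-{3-methoxy-4-[(triisopropylsilyl)oxy]phenyl}-6-[(triisopropylsilyl)oxy]-3,4-dihydronaphthalen-1(2H)-one
Product: 27 (3R,4S)-3-({[tert-butyl(dimethyl)silyl]oxy}methyl)-5-methoxy-4-{3-methoxy-4-[(triisopropylsilyl)oxy]phenyl}-6-[(triisopropylsilyl)oxy]-3,4-dihydronaphthalene-2-carbaldehyde, via allylic alcohol 26 (not isolated)
Conditions: NaBH4, CeCl3·7H2O, MeOH/THF, 0 °C; then 1 M HCl, 0 °C
Reagents that add atoms: water, O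
Why: Luche 1,2-reduction of the vinylogous ester carbonyl gives a benzylic, γ-methoxy allylic alcohol that ionises in dilute acid to a cation stabilised through C3=C9 by the methoxy oxygen, water adds at C9 and methanol leaves, so the oxygen function moves from C4 to C9 (Stork–Danheiser-type transposition) without touching C1 or C2.

Step 16
Reactants: 27 (3R,4S)-3-({[tert-butyl(dimethyl)silyl]oxy}methyl)-5-methoxy-4-{3-methoxy-4-[(triisopropylsilyl)oxy]phenyl}-6-[(triisopropylsilyl)oxy]-3,4-dihydronaphthalene-2-carbaldehyde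
Product: 28 vitedoin A, (3R,4S)-6-hydroxy-4-(4-hydroxy-3-methoxyphenyl)-3-(hydroxymethyl)-5-methoxy-3,4-dihydronaphthalene-2-carbaldehyde
Conditions: Bu4NF, AcOH, THF, 0 to 20 °C
Reagents that add atoms: none
Why: Fluoride-induced desilylation cleaves the two aryl triisopropylsilyl ethers and the primary tert-butyldimethylsilyl ether, and the acetic acid buffer keeps the phenols protonated so that the enal and the C1 and C2 centres are not exposed to strong base.

**Compound list**

1 | 2,3-dihydroxybenzaldehyde | O=Cc1cccc(O)c1O | starting material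
2 | sodium 2-(benzyloxy)-6-formylphenolate | [Na+].[O-]c1c(C=O)cccc1OCc1ccccc1 | intermediate (not isolated)
3 | 3-(benzyloxy)-2-methoxybenzaldehyde | COc1c(C=O)cccc1OCc1ccccc1 | intermediate
4 | 3-hydroxy-2-methoxybenzaldehyde | COc1c(O)cccc1C=O | intermediate
5 | 6-bromo-3-hydroxy-2-methoxybenzaldehyde | COc1c(O)ccc(Br)c1C=O | intermediate
6 | 6-bromo-2-methoxy-3-[(triisopropylsilyl)oxy]benzaldehyde | COc1c(O[Si](C(C)C)(C(C)C)C(C)C)ccc(Br)c1C=O | intermediate
7 | (R)-4-benzyl-2-oxazolidinone | O=C1OC[C@@H](Cc2ccccc2)N1 | starting material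
8 | diethylphosphonoacetic acid | CCOP(=O)(OCC)CC(=O)O | starting material
9 | (diethoxyphosphoryl)acetic pivalic anhydride | CCOP(=O)(OCC)CC(=O)OC(=O)C(C)(C)C | intermediate (not isolated)
10 | diethyl {2-[(4R)-4-benzyl-2-oxo-1,3-oxazolidin-3-yl]-2-oxoethyl}phosphonate | CCOP(=O)(OCC)CC(=O)N1C(=O)OC[C@H]1Cc1ccccc1 | intermediate
11 | (4R)-4-benzyl-3-[(2E)-3-ArA-prop-2-enoyl]-1,3-oxazolidin-2-one | COc1c(O[Si](C(C)C)(C(C)C)C(C)C)ccc(Br)c1/C=C/C(=O)N1C(=O)OC[C@H]1Cc1ccccc1 | intermediate
12 | 4-bromo-2-methoxyphenol | COc1cc(Br)ccc1O | starting material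
13 | (4-bromo-2-methoxyphenoxy)triisopropylsilane | COc1cc(Br)ccc1O[Si](C(C)C)(C(C)C)C(C)C | intermediate
14 | {3-methoxy-4-[(triisopropylsilyl)oxy]phenyl}magnesium bromide | COc1cc([Mg]Br)ccc1O[Si](C(C)C)(C(C)C)C(C)C | intermediate (not isolated)
15 | (4R)-4-benzyl-3-[(3S)-3-ArA-3-ArC-propanoyl]-1,3-oxazolidin-2-one | COc1cc([C@H](CC(=O)N2C(=O)OC[C@H]2Cc2ccccc2)c2c(Br)ccc(O[Si](C(C)C)(C(C)C)C(C)C)c2OC)ccc1O[Si](C(C)C)(C(C)C)C(C)C | intermediate
16 | trichlorotitanium Z-enolate of 15 | COc1cc([C@H](/C=C(\O[Ti](Cl)(Cl)Cl)N2C(=O)OC[C@H]2Cc2ccccc2)c2c(Br)ccc(O[Si](C(C)C)(C(C)C)C(C)C)c2OC)ccc1O[Si](C(C)C)(C(C)C)C(C)C | intermediate (not isolated)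
17 | (4R)-4-benzyl-3-[(2S,3S)-3-ArA-3-ArC-2-(hydroxymethyl)propanoyl]-1,3-oxazolidin-2-one | COc1cc([C@H]([C@@H](CO)C(=O)N2C(=O)OC[C@H]2Cc2ccccc2)c2c(Br)ccc(O[Si](C(C)C)(C(C)C)C(C)C)c2OC)ccc1O[Si](C(C)C)(C(C)C)C(C)C | intermediate
18 | (4R)-4-benzyl-3-[(2S,3S)-3-ArA-3-ArC-2-({[tert-butyl(dimethyl)silyl]oxy}methyl)propanoyl]-1,3-oxazolidin-2-one | COc1cc([C@H]([C@@H](CO[Si](C)(C)C(C)(C)C)C(=O)N2C(=O)OC[C@H]2Cc2ccccc2)c2c(Br)ccc(O[Si](C(C)C)(C(C)C)C(C)C)c2OC)ccc1O[Si](C(C)C)(C(C)C)C(C)C | intermediate
19 | (2R,3S)-3-ArA-3-ArC-2-({[tert-butyl(dimethyl)silyl]oxy}methyl)propan-1-ol | COc1cc([C@H]([C@@H](CO[Si](C)(C)C(C)(C)C)CO)c2c(Br)ccc(O[Si](C(C)C)(C(C)C)C(C)C)c2OC)ccc1O[Si](C(C)C)(C(C)C)C(C)C | intermediate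
20 | (2S,3S)-3-ArA-3-ArC-2-({[tert-butyl(dimethyl)silyl]oxy}methyl)propanal | COc1cc([C@H]([C@@H](CO[Si](C)(C)C(C)(C)C)C=O)c2c(Br)ccc(O[Si](C(C)C)(C(C)C)C(C)C)c2OC)ccc1O[Si](C(C)C)(C(C)C)C(C)C | intermediate
21 | (methoxymethyl)triphenylphosphonium chloride | COC[P+](c1ccccc1)(c1ccccc1)c1ccccc1.[Cl-] | starting material
22 | (methoxymethylidene)triphenylphosphorane | COC=P(c1ccccc1)(c1ccccc1)c1ccccc1 | intermediate (not isolated)
23 | (1E,3R,4S)-4-ArA-4-ArC-3-({[tert-butyl(dimethyl)silyl]oxy}methyl)-1-methoxybut-1-ene | COc1cc([C@H]([C@@H](CO[Si](C)(C)C(C)(C)C)/C=C/OC)c2c(Br)ccc(O[Si](C(C)C)(C(C)C)C(C)C)c2OC)ccc1O[Si](C(C)C)(C(C)C)C(C)C | intermediate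
24 | carbon monoxide | [C-]#[O+] | starting material
25 | (2E,3R,4S)-3-({[tert-butyl(dimethyl)silyl]oxy}methyl)-5-methoxy-2-(methoxymethylidene)-4-{3-methoxy-4-[(triisopropylsilyl)oxy]phenyl}-6-[(triisopropylsilyl)oxy]-3,4-dihydronaphthalen-1(2H)-one | COc1cc([C@H]2c3c(ccc(O[Si](C(C)C)(C(C)C)C(C)C)c3OC)C(=O)/C(=C/OC)[C@@H]2CO[Si](C)(C)C(C)(C)C)ccc1O[Si](C(C)C)(C(C)C)C(C)C | intermediate
26 | (2E,3R,4S)-3-({[tert-butyl(dimethyl)silyl]oxy}methyl)-5-methoxy-2-(methoxymethylidene)-4-{3-methoxy-4-[(triisopropylsilyl)oxy]phenyl}-6-[(triisopropylsilyl)oxy]-1,2,3,4-tetrahydronaphthalen-1-ol (carbinol centre not defined) | COc1cc([C@H]2c3c(ccc(O[Si](C(C)C)(C(C)C)C(C)C)c3OC)C(O)/C(=C/OC)[C@@H]2CO[Si](C)(C)C(C)(C)C)ccc1O[Si](C(C)C)(C(C)C)C(C)C | intermediate (not isolated)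
27 | (3R,4S)-3-({[tert-butyl(dimethyl)silyl]oxy}methyl)-5-methoxy-4-{3-methoxy-4-[(triisopropylsilyl)oxy]phenyl}-6-[(triisopropylsilyl)oxy]-3,4-dihydronaphthalene-2-carbaldehyde | COc1cc([C@H]2c3c(ccc(O[Si](C(C)C)(C(C)C)C(C)C)c3OC)C=C(C=O)[C@@H]2CO[Si](C)(C)C(C)(C)C)ccc1O[Si](C(C)C)(C(C)C)C(C)C | intermediate
28 | vitedoin A, (3R,4S)-6-hydroxy-4-(4-hydroxy-3-methoxyphenyl)-3-(hydroxymethyl)-5-methoxy-3,4-dihydronaphthalene-2-carbaldehyde | COc1cc([C@H]2c3c(ccc(O)c3OC)C=C(C=O)[C@@H]2CO)ccc1O | target

**Count**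

Total step count: 16. Longest linear sequence: 14 steps (steps 1–4, 6 and 8–16).

**Steps most likely to fail**

Step 14. Palladium may close onto the enol ether before it takes up CO (5-exo Heck closure to an indane), oxidative addition at the hindered, electron-rich C4a–Br bond may be slow, or palladium hydride may walk the exocyclic double bond into ring B, which would then aromatise and destroy C1 and C2. Fallback: from 23, bromine–lithium exchange (n-BuLi, THF, −78 °C) and a DMF quench would give the aryl aldehyde 2-[(1S,2R,3E)-2-({[tert-butyl(dimethyl)silyl]oxy}methyl)-4-methoxy-1-ArC-but-3-en-1-yl]-3-methoxy-4-[(triisopropylsilyl)oxy]benzaldehyde F1, in which C4 is already attached to C4a. Mild aqueous acid (oxalic acid, wet THF) would unmask the enol ether to the dialdehyde 2-[(1S,2S)-2-({[tert-butyl(dimethyl)silyl]oxy}methyl)-4-oxo-1-ArC-butyl]-3-methoxy-4-[(triisopropylsilyl)oxy]benzaldehyde F2. Dibenzylammonium trifluoroacetate would then close ring B by intramolecular aldol condensation of the only enolisable aldehyde (C9, through C3) onto the aryl aldehyde, with dehydration to the C3=C4 enal. This comes back to the route at 27 and bypasses 25 and 26.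

Step 8. Aryl transfer to a β-carbon flanked by an ortho bromine and an ortho methoxy group may be slow, and facial control by the benzyl group may be incomplete; a minor C1 epimer would be a diastereomer of 15 and would be removed there by chromatography or crystallisation. Fallback (catalyst control in place of auxiliary control): from 6, olefination with tert-butyl diethylphosphonoacetate (LiCl, i-Pr2NEt, MeCN) would give tert-butyl (2E)-3-ArA-prop-2-enoate F3, and 13 would be converted (n-BuLi, B(Oi-Pr)3, THF, −78 °C, then dilute acid) into {3-methoxy-4-[(triisopropylsilyl)oxy]phenyl}boronic acid F4. A Hayashi–Miyaura 1,4-addition of F4 to F3 (Rh(acac)(C2H4)2, the BINAP enantiomer that delivers the 3S adduct, dioxane/H2O, 100 °C) would give tert-butyl (3S)-3-ArA-3-ArC-propanoate F5. CF3CO2H in CH2Cl2 would free (3S)-3-ArA-3-ArC-propanoic acid F6, and acylation of 7 through the pivalic mixed anhydride (PivCl, Et3N, LiCl) would come back to the route at 15.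

Step 11. Hydride may attack the ring carbonyl of the auxiliary instead of the acyl carbonyl, which is shielded by branches at both C2 and C1, opening the oxazolidinone; prolonged exposure of the alkoxide could also let the silyl group migrate between the two oxygen atoms on C2. Fallback: from 18, LiOH/H2O2 (THF/H2O, 0 °C), whose hydroperoxide anion attacks the exocyclic carbonyl even of hindered imides, would give (2S,3S)-3-ArA-3-ArC-2-({[tert-butyl(dimethyl)silyl]oxy}methyl)propanoic acid F7, and BH3·SMe2 (THF, 0 °C) would reduce the acid chemoselectively, coming back to the route at 19.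

**Further compounds**

F1 | step 14 | 2-[(1S,2R,3E)-2-({[tert-butyl(dimethyl)silyl]oxy}methyl)-4-methoxy-1-ArC-but-3-en-1-yl]-3-methoxy-4-[(triisopropylsilyl)oxy]benzaldehyde | COc1cc([C@H]([C@@H](CO[Si](C)(C)C(C)(C)C)/C=C/OC)c2c(C=O)ccc(O[Si](C(C)C)(C(C)C)C(C)C)c2OC)ccc1O[Si](C(C)C)(C(C)C)C(C)C
F2 | step 14 | 2-[(1S,2S)-2-({[tert-butyl(dimethyl)silyl]oxy}methyl)-4-oxo-1-ArC-butyl]-3-methoxy-4-[(triisopropylsilyl)oxy]benzaldehyde | COc1cc([C@H]([C@@H](CO[Si](C)(C)C(C)(C)C)CC=O)c2c(C=O)ccc(O[Si](C(C)C)(C(C)C)C(C)C)c2OC)ccc1O[Si](C(C)C)(C(C)C)C(C)C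
F3 | step 8 | tert-butyl (2E)-3-ArA-prop-2-enoate | COc1c(O[Si](C(C)C)(C(C)C)C(C)C)ccc(Br)c1/C=C/C(=O)OC(C)(C)C
F4 | step 8 | {3-methoxy-4-[(triisopropylsilyl)oxy]phenyl}boronic acid | COc1cc(B(O)O)ccc1O[Si](C(C)C)(C(C)C)C(C)C
F5 | step 8 | tert-butyl (3S)-3-ArA-3-ArC-propanoate | COc1cc([C@H](CC(=O)OC(C)(C)C)c2c(Br)ccc(O[Si](C(C)C)(C(C)C)C(C)C)c2OC)ccc1O[Si](C(C)C)(C(C)C)C(C)C
F6 | step 8 | (3S)-3-ArA-3-ArC-propanoic acid | COc1cc([C@H](CC(=O)O)c2c(Br)ccc(O[Si](C(C)C)(C(C)C)C(C)C)c2OC)ccc1O[Si](C(C)C)(C(C)C)C(C)C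
F7 | step 11 | (2S,3S)-3-ArA-3-ArC-2-({[tert-butyl(dimethyl)silyl]oxy}methyl)propanoic acid | COc1cc([C@H]([C@@H](CO[Si](C)(C)C(C)(C)C)C(=O)O)c2c(Br)ccc(O[Si](C(C)C)(C(C)C)C(C)C)c2OC)ccc1O[Si](C(C)C)(C(C)C)C(C)C
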